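The readings stem from a simulated flask with constants of no real substance; scatter was added.

How much target does the flask hold at 3.0 d, and which change adds most?

the same everywhere: starting material 0.031 M; gas phase 2.2 mM (held); protic impurity 0.0155 M; catalyst 15 mol%

| run | added ligand | remark | time |
|---|---|---|---|
| south | 1.5 mM | run made earlier |  |
| north-east | 6 mM | run made earlier |  |
| flask | 3.0 mM |  | 3.0 d |

| run | time / h | target / % |
|---|---|---|
| south | 4.00 | 13 |
| south | 10.0 | 23 |
| south | 20.0 | 34 |
| south | 30.0 | 41 |
| south | 40.0 | 51 |
| north-east | 3.00 | 0 |
| north-east | 6.00 | 3 |
| north-east | 12.0 | 6 |
| north-east | 25.0 | 1 |
| north-east | 40.0 | 8 |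

(each reading ± 2 percentage points)

- a species is counted by the starting material in it: one self-condensation product counts as two
- at the start none of the gas is dissolved
- steps that have been proposed: 2 starting material -> self-condensation product; gas phase <-> dissolved gas; starting material + dissolved gas + catalyst -> catalyst + target; catalyst + added ligand <-> idle complex; dissolved gas + protic impurity -> quenched reagent

- target at 3.0 d, in percent of the starting material charged
- the change that raises the amount of target at 3.0 d, in percent of the starting material charged most ("none" if none brings more than 2 percentage points) (alpha / gamma / zeta / none)
- amount of target at 3.0 d, in percent of the starting material charged, after gamma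

- alpha: doubling the amount of catalyst, all else as stated
- gamma: doubling the saturation concentration of gas phase, all else as stated
- zeta: doubling the transfer coefficient of the gas phase, all else as stated

We build the flask up one process at a time. The catalyst charged is 4.65 mM. North-east, with ligand above that, shows 8% at 40.0 h where south shows 51%, so we read the ligand as taking catalyst one for one. That leaves 3.15 mM free in south and 1.65 mM in the flask.

Take the main step first, as a pseudo-first-order decay with its rate in proportion to free catalyst. South's first reading gives 0.0325 h⁻¹. With no ligand, the flask would reach 96.8%. With the ligand, it reaches 70.6%.

Now add self-condensation. As an approximation, reciprocal yields add like resistances in series: the reciprocal of the target equals the reciprocal of the main-step yield plus half the ratio of self-condensation to main step at the start, a selectivity factor. South's last reading stands against a main-step yield of 72.7%, so that ratio is 1.17 there. This gives the break-even free catalyst, the level at which both routes take starting material equally fast at the start: 3.69 mM. With starting material and gas as charged in south, the ratio in a flask is this level over its free catalyst.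

The flask's ratio is 2.24, so we commit to 39.5%. Gas and protic impurity stand as in south, so we add nothing for them. Doubling the catalyst leaves 6.30 mM free, more than the 3.30 mM that doubling the gas amounts to, so we choose alpha. Gamma doubles the main step's rate at the same free catalyst, so the ratio falls to 1.12 and we reckon 60.5%.

The forecast, in its words “Ligand binds the catalyst tightly”, gave 41%, alpha and 58%.

The simulation gives 42.5%, and 63.7% after gamma. The best change is alpha, worth 34 percentage points, against 21 points for gamma and 0.094 points for zeta.

    2 starting material → self-condensation product (k = 0.00970 M⁻¹ min⁻¹)
    gas phase ⇌ dissolved gas, rate k2*(csat - [dissolved gas]) (kL = 1.00 min⁻¹)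
    starting material + dissolved gas + catalyst → catalyst + target (k = 68.0 M⁻² min⁻¹)
    catalyst + added ligand ⇌ idle complex (K = 10000 M⁻¹, k = 9.40 M⁻¹ min⁻¹)
    dissolved gas + protic impurity → quenched reagent (k = 0.430 M⁻¹ min⁻¹)

In the neighbouring flask with 7.50 mM of ligand, the subtraction fails, since ligand exceeds catalyst by 2.85 mM. The binding constant then leaves 0.163 mM free. Against the break-even level that is a ratio of 22.6, and the reciprocal sum gives 4.98% target. That flask holds 5.88% target at 3.00 d, with 3.23% of its catalyst free and 68.1% in self-condensation product.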